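63.3% of the coupling partner charged had become target when the dawn run levelled off. I called this the partner yield: target at the plateau as a fraction of the partner charge. The impurity charge equalled 33.3% of the partner charge. That left 66.7%, against a yield of 63.3%, so I read the coupling partner as the limiting reagent, partly lost to the impurity.

| flask | substrate | coupling partner | protic impurity | free catalyst | remark |
|---|---|---|---|---|---|
| dawn | 0.80 M | 0.72 M | 0.24 M | 110 mM | run made earlier |
| winter | 1.8 M | 0.72 M | 0.24 M | 110 mM | run made earlier |
| flask | 1.2 M | 0.720 M | 0.240 M | 110 mM |  |

| run | time / h | target / % |
|---|---|---|
| dawn | 0.667 | 46.5 |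
| dawn | 2.00 | 55.4 |
| dawn | 3.00 | 56.6 |
| dawn | 5.00 | 57.0 |
| winter | 1.33 | 25.2 |
| winter | 2.50 | 26.2 |
| winter | 4.00 | 25.0 |
| winter | 5.00 | 25.2 |

(scatter of a reading: 1 percentage point)

- no earlier run changes the charge of free catalyst; that part of a forecast is a guess
- no earlier run changes the charge of coupling partner; that part of a forecast is a guess

* factor on the rate of making target when 30% of the substrate are converted if coupling partner is charged twice over
* factor on the rate when 30% of the substrate are converted if free catalyst is charged at 1200 mM instead

I had to decide what to change in the next run. The yield put the flask's plateau at 38.0% of its substrate. At 30% conversion, taken as target, that left room of 8 percentage points. So I chose to change the partner charge. A doubled charge, with the added partner counted in full, gave room of 68 points. I assumed that the rate followed this room, which gave a factor of 8.50. No run tested the catalyst, so I guessed first order, a factor of 10.9.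

The forecast differed from both figures: it gave 7 (range 3.5 to 10) and 8 (range 3 to 12), noting “Catalyst order is untested”.

The flask gave factors of 3.94 for the doubled partner and 13.5 for the larger catalyst charge.

    coupling partner + free catalyst → catalyst intermediate A (k = 0.620 L mol⁻¹ min⁻¹)
    substrate + catalyst intermediate A → catalyst intermediate B (k = 19.0 L mol⁻¹ min⁻¹)
    catalyst intermediate B → catalyst intermediate C (k = 0.900 min⁻¹)
    catalyst intermediate C ⇌ free catalyst + target (K = 1.60 M, k = 1.00 min⁻¹)
    coupling partner + protic impurity → quenched reagent (k = 0.590 L mol⁻¹ min⁻¹)

At 5.00 h the flask held 38.0% target, the plateau that the partner yield gave, with 60% of its substrate and 0% of its coupling partner left. On the winter run the same yield gives 25.3%, and winter read 25.2%. At the start of the flask, the partner's use by free catalyst stood at 0.48 of its use by the impurity. The quench is one reason for the flask's rate: without it, the rate at 30% conversion would be 2.35 times the actual one.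

The runs are calculated for an exercise; scatter was added.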